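The plan rests on reading C19, the carboxyl carbon on quaternary C4 of ring A (C1–C5, C10), as a former ring atom. Ring A is therefore carried as a cycloheptene, C10–C1–C2–C3–C19=C4–C5, trans-fused to ring B and made from (R)-carvone by two alkylations at C10 and ring-closing metathesis. In the key step a bulky aluminium Lewis acid opens its 4β,19β-epoxide at C4 and C3 shifts from C19 to C4. One operation contracts the seven-membered ring to ring A, sets the C4 quaternary centre and expels C19 as the axial aldehyde. The surviving carvone enone then takes up C11–C16 and delivers the 8α-hydroxyl.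

Key step: step 5

Remark on the chemistry: labdane numbering (C1–C20) is used for every intermediate. β is the face of the C10 methyl (C20) and α the opposite face. Compound 2 is carried on as its C10-epimer mixture, and its SMILES shows the expected major epimer.

Step 1
Reactants: 1 (R)-(−)-carvone
Product: 2 6-methylcarvone (carvone methylated at C10)
Conditions: LDA, THF, −78 °C; MeI, −78 to 0 °C
Reagents that add atoms: iodomethane CI
Why: Kinetic α′-deprotonation of the cross-conjugated enone and SN2 methylation (enolate alkylation) place C20 on C10; the methyl should enter mainly anti to the C5 isopropenyl group, but this centre is planarised again in step 2, so its configuration is of no consequence.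

Step 2
Reactants: 2 6-methylcarvone; 3 5-iodopent-1-ene
Product: 4 (5S,6S)-2,6-dimethyl-6-(pent-4-en-1-yl)-5-(prop-1-en-2-yl)cyclohex-2-en-1-one (10α-pentenyl, 10β-methyl)
Conditions: LDA, THF, −78 to 0 °C; DMPU, 3, 0 °C to rt
Reagents that add atoms: none
Why: Second enolate alkylation: the tetrasubstituted C9/C10 dienolate should take up the primary iodide on the face anti to the neighbouring C5 isopropenyl group, so the chain becomes 10α and C20 10β, which fixes quaternary C10 relative to the carvone stereocentre C5.

Step 3
Reactants: 4 dialkylated carvone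
Product: 5 trans-fused 2,5,9a-trimethyl-4,4a,7,8,9,9a-hexahydro-1H-benzo[7]annulen-1-one (5α-H, 10β-CH3; seven-membered ring C10–C1–C2–C3–C19=C4–C5)
Conditions: Grubbs II (5 mol %), toluene (2 mM), 80 °C
Reagents that add atoms: none
Why: Ring-closing olefin metathesis: the catalyst loads on the monosubstituted alkene and closes onto the isopropenyl group, the two arms being trans-diequatorial on ring B, while the α-methyl enone C7=C8 is too hindered and electron-poor to take part; no stereocentre is formed and the trans fusion follows from C5 and C10.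

Step 4
Reactants: 5 bicyclic dienone
Product: 7 4β,19β-epoxy enone, via bromohydrin 6 (not isolated)
Conditions: NBS, DME/H2O, 0 °C; then K2CO3, MeOH, rt
Reagents that add atoms: water O; N-bromosuccinimide O=C1CCC(=O)N1Br (bromine only in 6)
Why: Halohydrin formation and intramolecular Williamson closure: the bromonium ion should form on the open α face of the only electron-rich alkene and be opened by water at tertiary C4 from the β face (Markovnikov, trans-diaxial), so that base closes the epoxide on the β face, which a peracid would avoid because of the axial C10 methyl; this sets C4 and C19.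

Step 5
Reactants: 7 4β,19β-epoxy enone
Product: 8 1,4a,6-trimethyl-5-oxo-1,2,3,4,4a,5,8,8a-octahydronaphthalene-1-carbaldehyde (4β-CHO = C19 axial, 4α-CH3 = C18, 5α-H, 10β-CH3)
Conditions: MABR (2.2 equiv, from Me3Al and 4-bromo-2,6-di-tert-butylphenol), CH2Cl2, −78 to −40 °C; aq. HCl
Reagents that add atoms: none
Why: The oxophilic aluminium Lewis acid binds the epoxide oxygen and lengthens the C4–O bond, since only C4 can carry tertiary cation character; as that bond breaks, the C19–C3 σ-bond, lying on the α side anti to the departing oxygen, shifts to C4 and C19 becomes the aldehyde carbon (Meinwald/semipinacol rearrangement of a trisubstituted epoxide, the closest known type being the epoxide-to-aldehyde rearrangement promoted by bulky aluminium phenoxides). Ring A (C1–C5, C10) is closed not by a cyclisation mode but by this suprafacial 1,2-alkyl shift, a 7→6 ring contraction that trades cycloheptane strain for a chair cyclohexane. The only new stereocentre, C4, is set by inversion at the carbon that loses oxygen: C3 enters from the α face, so C19 stays on the β (axial) face where the oxygen was and C18 becomes equatorial, which means the epoxide configuration from step 4 controls it. The step needs C4–O over C19–O cleavage, secured by tertiary versus secondary cation stability, and alkyl over hydride migration, which the very bulky aluminium phenoxide and the release of ring strain should favour. The enone only ties up one equivalent of Lewis acid, and C5 and C10 are not touched.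

Step 6
Reactants: 8 keto aldehyde
Product: 9 1,4a,6-trimethyl-5-oxo-1,2,3,4,4a,5,8,8a-octahydronaphthalene-1-carboxylic acid (C19 acid, axial)
Conditions: NaClO2, NaH2PO4, 2-methylbut-2-ene, t-BuOH/H2O, rt
Reagents that add atoms: sodium chlorite [Na+].[O-]Cl=O
Why: Pinnick oxidation: chlorous acid adds to the hindered aldehyde and fragments to the acid without touching the enone, the alkene scavenger removing HOCl; no stereocentre is affected.

Step 7
Reactants: 9 enone acid
Product: 11 1,4a,6-trimethyl-5-methylidene-1,2,3,4,4a,5,8,8a-octahydronaphthalene-1-carboxylic acid (7,9(11)-diene), via β-hydroxysilane 10 (not isolated)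
Conditions: TMSCH2MgCl (4 equiv), CeCl3, THF, −78 to 0 °C; then aq. HF, MeCN, rt
Reagents that add atoms: (trimethylsilyl)methylmagnesium chloride C[Si](C)(C)C[Mg]Cl
Why: Cerium-modified Peterson olefination: the non-basic organocerium reagent adds 1,2 to the hindered C9 ketone (its first equivalent only deprotonates the acid, whose carboxylate is inert), and acid-induced loss of the β-silyl and hydroxyl groups places the double bond regiospecifically at C9=C11; the transient C9 carbinol centre is destroyed.

Step 8
Reactants: 12 methyl (R)-2,2-dimethyl-1,3-dioxolane-4-carboxylate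
Product: 14 (S)-[2-(2,2-dimethyl-1,3-dioxolan-4-yl)allyl]trimethylsilane, via bis(silylmethyl)carbinol 13 (not isolated)
Conditions: TMSCH2MgCl (4 equiv), CeCl3, THF, −78 °C to rt; then SiO2, CH2Cl2, rt
Reagents that add atoms: (trimethylsilyl)methylmagnesium chloride C[Si](C)(C)C[Mg]Cl
Why: Double addition of the organocerium reagent to the ester followed by Peterson elimination of one silyl group gives the 2-substituted allylsilane; the low basicity of the reagent should keep the α-alkoxy stereocentre (future C14) from epimerising.

Step 9
Reactants: 14 allylsilane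
Product: 15 (S)-4-(3-bromoprop-1-en-2-yl)-2,2-dimethyl-1,3-dioxolane
Conditions: NBS, CH2Cl2, −78 to 0 °C
Reagents that add atoms: N-bromosuccinimide O=C1CCC(=O)N1Br
Why: Electrophilic bromodesilylation (SE2′) of the allylsilane: bromine adds to the CH2= terminus and the β-silyl cation loses silicon; both allyl termini are CH2, so the transposition is degenerate and C14 is not touched.

Step 10
Reactants: 11 diene acid; 15 allylic bromide
Product: 17 (14S)-14,15-O-isopropylidene-14,15-dihydroxylabda-7,13(16)-dien-19-oic acid, via alkylborane 16 (not isolated)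
Conditions: LiOt-Bu (1 equiv), then 9-BBN-H, THF, 60 °C; then LiOt-Bu, CuI (10 mol %), 15, THF, 40 °C; aq. citric acid
Reagents that add atoms: 9-borabicyclo[3.3.1]nonane B1C2CCCC1CCC2 (boron and its ring only in 16)
Why: Hydroboration followed by copper-catalysed allyl–alkyl coupling of the B-alkyl-9-BBN borate: 9-BBN adds to the only 1,1-disubstituted alkene from the α face, away from the axial C10 methyl, which sets 9α-H with C11 equatorial, and the alkylcopper formed by B-to-Cu transmetalation substitutes the allylic bromide, SN2 and SN2′ attack giving the same C11–C12 bond and C13=C16 methylene.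

Step 11
Reactants: 17 labdadienoic acid acetonide
Product: 18 7α,8α-epoxide of 17
Conditions: mCPBA (1.05 equiv), NaHCO3, CH2Cl2, 0 °C
Reagents that add atoms: 3-chloroperoxybenzoic acid O=C(OO)c1cccc(Cl)c1
Why: Prilezhaev epoxidation: trisubstituted C7=C8 is the most electron-rich alkene (C13=C16 is 1,1-disubstituted and deactivated by the allylic C14–O bond) and the peracid should approach from the α face opposite the axial C10 methyl, which fixes the C8–O bond as 8α.

Step 12
Reactants: 18 epoxy acid
Product: 19 (14S)-8α-hydroxy-14,15-O-isopropylidene-14,15-dihydroxylabd-13(16)-en-19-oic acid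
Conditions: LiEt3BH (4 equiv), THF, 0 °C to reflux; aq. HCl (cold, brief)
Reagents that add atoms: none
Why: SN2 opening of the epoxide by Super-Hydride at the less substituted C7 leaves the 8α C–O bond intact and gives the tertiary 8α-alcohol with C17 β, while the lithium carboxylate formed first is not reduced.

Step 13
Reactants: 19 hydroxy acid acetonide
Product: 20 (14S)-8α,14,15-trihydroxylabd-13(16)-en-19-oic acid (CNP0216809.1)
Conditions: AcOH/H2O/THF (3:1:1), 40 °C
Reagents that add atoms: none
Why: Acid-catalysed acetal hydrolysis under conditions mild enough for the tertiary 8α-hydroxyl and the allylic 14-hydroxyl; no stereocentre is touched.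

Compound list
1 | (R)-(−)-carvone | CC1=CC[C@H](CC1=O)C(C)=C | starting material
2 | 6-methylcarvone, (5R,6S) epimer expected as major | CC1=CC[C@@H](C(C)=C)[C@H](C)C1=O | intermediate
3 | 5-iodopent-1-ene | C=CCCCI | starting material
4 | (5S,6S)-2,6-dimethyl-6-(pent-4-en-1-yl)-5-(prop-1-en-2-yl)cyclohex-2-en-1-one | CC1=CC[C@@H](C(C)=C)[C@](C)(CCCC=C)C1=O | intermediate
5 | trans-fused 2,5,9a-trimethyl-4,4a,7,8,9,9a-hexahydro-1H-benzo[7]annulen-1-one | O=C1[C@@]2(C)CCCC=C(C)[C@@H]2CC=C1C | intermediate
6 | 19α-bromo-4β-hydroxy bromohydrin of 5 (not isolated) | O=C1[C@@]2(C)CCC[C@@H](Br)[C@](C)(O)[C@@H]2CC=C1C | intermediate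
7 | 4β,19β-epoxide of 5 | O=C1[C@@]2(C)CCC[C@@H]3O[C@]3(C)[C@@H]2CC=C1C | intermediate
8 | ring-contracted keto aldehyde (4β-CHO, 4α-CH3) | O=C1[C@@]2(C)CCC[C@](C)(C=O)[C@@H]2CC=C1C | intermediate
9 | enone C19 acid | O=C1[C@@]2(C)CCC[C@](C)(C(=O)O)[C@@H]2CC=C1C | intermediate
10 | C9 β-hydroxysilane (9β-OH, 9α-CH2SiMe3; not isolated) | C[Si](C)(C)C[C@@]1(O)[C@@]2(C)CCC[C@](C)(C(=O)O)[C@@H]2CC=C1C | intermediate
11 | 7,9(11)-diene C19 acid | C=C1[C@@]2(C)CCC[C@](C)(C(=O)O)[C@@H]2CC=C1C | intermediate
12 | methyl (R)-2,2-dimethyl-1,3-dioxolane-4-carboxylate | COC(=O)[C@H]1COC(C)(C)O1 | starting material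
13 | 2-[(R)-2,2-dimethyl-1,3-dioxolan-4-yl]-1,3-bis(trimethylsilyl)propan-2-ol (not isolated) | C[Si](C)(C)CC(O)(C[Si](C)(C)C)[C@H]1COC(C)(C)O1 | intermediate
14 | (S)-[2-(2,2-dimethyl-1,3-dioxolan-4-yl)allyl]trimethylsilane | C=C(C[Si](C)(C)C)[C@H]1COC(C)(C)O1 | intermediate
15 | (S)-4-(3-bromoprop-1-en-2-yl)-2,2-dimethyl-1,3-dioxolane | C=C(CBr)[C@H]1COC(C)(C)O1 | intermediate
16 | C11 B-alkyl-9-BBN of 11 (9α-H; not isolated, drawn as the free acid) | C1CC2CCCC(C1)B2C[C@@H]3[C@@]4(C)CCC[C@](C)(C(=O)O)[C@@H]4CC=C3C | intermediate
17 | (14S)-14,15-O-isopropylidene-14,15-dihydroxylabda-7,13(16)-dien-19-oic acid | C=C(CC[C@@H]1[C@@]2(C)CCC[C@](C)(C(=O)O)[C@@H]2CC=C1C)[C@H]1COC(C)(C)O1 | intermediate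
18 | 7α,8α-epoxide of 17 | C=C(CC[C@@H]1[C@@]2(C)CCC[C@](C)(C(=O)O)[C@@H]2C[C@H]3O[C@@]13C)[C@H]1COC(C)(C)O1 | intermediate
19 | 8α-hydroxy acid acetonide | C=C(CC[C@@H]1[C@@]2(C)CCC[C@](C)(C(=O)O)[C@@H]2CC[C@@]1(C)O)[C@H]1COC(C)(C)O1 | intermediate
20 | (14S)-8α,14,15-trihydroxylabd-13(16)-en-19-oic acid | C=C(CC[C@@H]1[C@@]2(C)CCC[C@](C)(C(=O)O)[C@@H]2CC[C@@]1(C)O)[C@H](O)CO | target

Total step count: 13. Longest linear sequence: 11 (steps 1–7 and 10–13).

Steps most likely to fail

**Step 5.** Hydride migration from C19 to C4 may outrun the shift of C3, so that the ring keeps its size. A long-lived C4 cation may also erode the transfer of configuration. The fallback sets out from 5 and comes back at 8. It separates ionisation from migration and uses the innate α-face preference of 5.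
- mCPBA (NaHCO3, CH2Cl2, 0 °C) should give the 4α,19α-epoxide F1.
- HBr in Et2O at low temperature should open it at tertiary C4 with inversion, giving the 4β-bromo-19α-hydroxy bromohydrin F2.
- AgBF4 in CH2Cl2 should abstract bromide while C3 shifts anti to the 4β C–Br bond (halohydrin semipinacol ring contraction). This double inversion leads to the same aldehyde 8.

**Step 10.** Three things may go wrong: slow hydroboration of the congested diene terminus, sluggish boron-to-copper transfer of the β-branched alkyl group, or O-allylation of the carboxylate. The fallback sets out from 11 and 15 and comes back at 17. It replaces the polar coupling by a radical one.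
- Borane 16 is oxidised (H2O2, NaOH) to the C11 primary alcohol F3.
- An Appel reaction (I2, PPh3, imidazole) gives the C11 iodide F4.
- Bromide 15 is converted with Bu3SnLi into the 2-substituted allylstannane F5.
- A Keck radical allylation of F4 with F5 (AIBN, benzene, 80 °C) forms the C11–C12 bond.

**Step 2.** SN2 attack of the unactivated iodide at the congested tetrasubstituted enolate carbon may be slow. That leaves room for proton transfer and O-alkylation. The fallback sets out from 2 and comes back at 4. It uses an activated electrophile and then extends the chain by cross-coupling.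
- LDA and allyl bromide give the 10α-allyl ketone F6, with the same facial control.
- Luche reduction masks the enone as the 9β-allylic alcohol F7.
- 9-BBN (2.2 equiv) takes up the hydroxyl group and hydroborates only the monosubstituted alkene, giving the bis-boryl compound F8.
- B-alkyl Suzuki–Miyaura coupling with vinyl bromide (PdCl2(dppf), aq. NaOH, THF) gives the pentenyl alcohol F9.
- MnO2 returns enone 4.

Further compounds
F1 | step 5 | 4α,19α-epoxide of 5 | O=C1[C@@]2(C)CCC[C@H]3O[C@@]3(C)[C@@H]2CC=C1C
F2 | step 5 | 4β-bromo-19α-hydroxy bromohydrin | O=C1[C@@]2(C)CCC[C@@H](O)[C@](C)(Br)[C@@H]2CC=C1C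
F3 | step 10 | C11 primary alcohol (9α-H) of the C19 acid | OC[C@@H]1[C@@]2(C)CCC[C@](C)(C(=O)O)[C@@H]2CC=C1C
F4 | step 10 | C11 iodide of the C19 acid | IC[C@@H]1[C@@]2(C)CCC[C@](C)(C(=O)O)[C@@H]2CC=C1C
F5 | step 10 | (S)-tributyl[2-(2,2-dimethyl-1,3-dioxolan-4-yl)allyl]stannane | C=C(C[Sn](CCCC)(CCCC)CCCC)[C@H]1COC(C)(C)O1
F6 | step 2 | 10α-allyl-10β-methyl carvone | CC1=CC[C@@H](C(C)=C)[C@](C)(CC=C)C1=O
F7 | step 2 | 9β-allylic alcohol of F6 | CC1=CC[C@@H](C(C)=C)[C@](C)(CC=C)[C@H]1O
F8 | step 2 | O,C-bis(9-BBN) adduct of F7 | CC1=CC[C@@H](C(C)=C)[C@](C)(CCCB2C3CCCC2CCC3)[C@H]1OB1C2CCCC1CCC2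
F9 | step 2 | 10α-pentenyl 9β-allylic alcohol | CC1=CC[C@@H](C(C)=C)[C@](C)(CCCC=C)[C@H]1O
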